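Assumption and notation: the C5 ester is read as drawn, (Z)-2-methylbut-2-enoate (angelate). Positions use eremophilane numbering: C3 = CH–OAc, C4 = CH–CH3, C5 = quaternary C–CH3, C6=C7(Ac), C8 = ring C=O, C9 = CH–O-angelate, C10 = C–OH. β is the face of the C5 methyl. The target is 3S,4R,5R,9S,10R, that is 3β-OAc, 4β-Me, 5β-Me, 10β-OH and 9α-O-angelate.

**Retrosynthetic overview**
1. The C9–O(angelate) bond is made last. Angelic acid opens the 9β,10β-epoxy enedione 14 at C9 with inversion, which sets C9 and releases the 10β-OH.
2. The C7 acetyl and the C6=C7 alkene come from epoxy ketone 10 by C-acylation and selenoxide elimination. The 3-OAc is installed in the same acylation.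
3. The 3β-OH and the β-epoxide come from dione 8 by bulky-hydride reduction, followed by Weitz–Scheffer epoxidation during the peroxide work-up.
4. The C4 methyl and C3 oxygen come from (S)-Wieland–Miescher ketone 4 by methylenation, allylic oxidation and face-selective hydrogenation.
5. Ring order: ring A is bought as dione 1, and ring B is closed in step 1 by an organocatalytic Robinson annulation. The oxirane is a transient third ring.

**Step 1**
Reactants: 1 2-methylcyclohexane-1,3-dione; 2 methyl vinyl ketone
Product: 4 (S)-Wieland–Miescher ketone, via triketone 3 (not isolated)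
Conditions: Et3N (1 mol %), neat, rt; then N-Ts-(Sa)-binam-L-prolinamide (2 mol %), PhCO2H (1 mol %), neat, rt, 5 d; one recrystallisation (hexane–EtOAc)
Reagents that add atoms: methyl vinyl ketone (2), C=CC(C)=O
Why: Robinson annulation, in which Michael addition of the 1,3-dione to MVK is followed by a prolinamide-catalysed enamine aldol condensation (Hajos–Parrish–Eder–Sauer–Wiechert type) that differentiates the two enantiotopic ring carbonyls and sets the quaternary C5 as (S) (about 94% ee, >99% after recrystallisation).

**Step 2**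
Reactants: 4 (S)-Wieland–Miescher ketone
Product: 5 (4aR)-4a-methyl-5-methylidene-4,4a,5,6,7,8-hexahydronaphthalen-2(3H)-one
Conditions: Ph3PCH3Br (1.15 equiv), KOt-Bu (1.1 equiv), THF, 0 °C; add 4, −40 → 0 °C
Reagents that add atoms: methyltriphenylphosphonium bromide, C[P+](c1ccccc1)(c1ccccc1)c1ccccc1.[Br-]
Why: Wittig methylenation, in which about one equivalent of ylide takes the saturated C4 ketone faster than the less electrophilic vinylogous enone carbonyl (the same order as in borohydride reduction and ketalisation of this dione), leaving C5 untouched.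

**Step 3**
Reactants: 5 4-methylidene enone
Product: 7 (4aS)-4a-methyl-5-methylidene-4,4a,7,8-tetrahydronaphthalene-2,6(3H,5H)-dione, via allylic alcohol 6 (not isolated)
Conditions: SeO2 (0.3 equiv), t-BuOOH (2 equiv, decane), CH2Cl2, rt; aq. Na2SO3 wash, dry; DMP (1.2 equiv), CH2Cl2, 0 °C → rt
Reagents that add atoms: tert-butyl hydroperoxide, CC(C)(C)OO (terminal O source); selenium dioxide, O=[Se]=O (catalytic O carrier)
Why: Riley-type SeO2 allylic oxidation (ene reaction, then [2,3]-shift) can only use the C3 hydrogens because the other allylic carbon C5 is quaternary and the enone alkene is too electron-poor, and Dess–Martin oxidation then converges both C3 epimers on one exocyclic enone that cannot isomerise into the ring.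

**Step 4**
Reactants: 7 exocyclic enone
Product: 8 (4aR,5R)-4a,5-dimethyl-4,4a,7,8-tetrahydronaphthalene-2,6(3H,5H)-dione
Conditions: H2 (1 atm), RhCl(PPh3)3 (5 mol %), toluene, rt
Reagents that add atoms: none
Why: Wilkinson hydrogenation reduces the unhindered 1,1-disubstituted alkene and not the trisubstituted C9=C10 enone, and syn delivery of H2 to the α face, opposite the adjacent axial C5 methyl, sets C4 with its methyl β (cis to the C5 methyl) under neutral, non-epimerising conditions.

**Step 5**
Reactants: 8 4,5-dimethyl ene-dione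
Product: 10 9β,10β-epoxy-3β-hydroxy ketone, via 3β-alcohol 9 (not isolated)
Conditions: L-Selectride (1.05 equiv), THF, −78 °C, 1 h; then MeOH, 3 M NaOH, 30% H2O2, 0 °C → rt
Reagents that add atoms: hydrogen peroxide, OO
Why: Bulky-hydride reduction by equatorial attack from the α face (away from the syn-axial C5 methyl, as in the L-Selectride route to cis-2-methylcyclohexanol) gives the axial 3β-alcohol (3S) and spares the β,β-disubstituted enone, and the NaOH/H2O2 that destroys the borane then performs the Weitz–Scheffer epoxidation, with HOO− adding to C10 cis to the angular methyl (as in Δ4-3-keto steroids, β major) to set C9 and C10.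

**Step 6**
Reactants: 10 epoxy hydroxy ketone
Product: 11 3β-acetoxy-7-acetyl-9β,10β-epoxy-8-ketone (enolised β-diketone)
Conditions: LiHMDS (3.2 equiv), THF, −78 °C; 1-acetylbenzotriazole (2.2 equiv), −78 → −20 °C; AcOH quench
Reagents that add atoms: 1-acetyl-1H-benzotriazole, CC(=O)n1nnc2ccccc12
Why: Kinetic enolisation is possible only at C7 (C9 is an oxirane CH), so the enolate is C-acylated by the N-acylbenzotriazole (Claisen-type acylation) while the C3 lithium alkoxide is O-acetylated in the same flask, the third equivalent of base holding the product as its stable β-diketonate, and no stereocentre is touched.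

**Step 7**
Reactants: 11 epoxy β-diketone acetate
Product: 14 epoxy enedione acetate, via selenide 12 (not isolated), via selenoxide 13 (not isolated)
Conditions: LiHMDS (1.05 equiv), THF, −78 °C; PhSeCl (1.1 equiv); then 30% H2O2 (3 equiv), CH2Cl2, 0 °C
Reagents that add atoms: none
Why: Selenenylation of the β-diketonate at C7, oxidation and selenoxide syn-elimination (the standard dehydrogenation of β-dicarbonyls) can only remove a C6 hydrogen and gives the 2-acyl enone, and the oxirane survives because no acidic halide source is present.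

**Step 8**
Reactants: 14 epoxy enedione acetate; 15 angelic acid
Product: 16 target, (1S,4aR,5R,6S,8aR)-6-acetoxy-3-acetyl-8a-hydroxy-4a,5-dimethyl-2-oxo-1,2,4a,5,6,7,8,8a-octahydronaphthalen-1-yl (2Z)-2-methylbut-2-enoate
Conditions: 15 (2.0 equiv), TBD (1,5,7-triazabicyclo[4.4.0]dec-5-ene, 20 mol %), toluene, 4 Å MS, 35 °C, halide-free
Reagents that add atoms: angelic acid (15), C/C=C(/C)C(=O)O
Why: Proposed new method: guanidinium–carboxylate ion-pair catalysis of a Cα-selective acyloxylative opening of an α,β-epoxy ketone, in which TBD is protonated by angelic acid and the two N–H bonds of TBD-H+ bridge the C8 carbonyl oxygen and the angelate so that the carboxylate oxygen lies on the σ*(C9–O) axis on the α face; π*(C=O)/σ*(C–O) mixing (the effect that accelerates SN2 at α-halo ketones) together with the fully substituted, neopentyl nature of C10 directs attack to C9; a second angelic acid protonates the departing oxirane oxygen so that no free alkoxide forms (avoiding retro-aldol, E1cB and acyl shift); inversion gives the 9α-angelate (9S) trans to the retained 10β-OH (10R); the Z-alkene is safe because the acid carbonyl is never activated and no halide is present (halide would cause double inversion); the closest known reaction types are onium-salt- or (salen)Co-carboxylate-catalysed addition of carboxylic acids to simple epoxides and the Cα-opening of α,β-epoxy ketones (for example 4β,5β-epoxy-3-keto steroids) by halide, thiolate or azide, whereas a carboxylic acid has not been shown on a trisubstituted epoxy enedione with retention of the β-hydroxyl.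

**Compound list**
1 | 2-methylcyclohexane-1,3-dione | CC1C(=O)CCCC1=O | starting material
2 | methyl vinyl ketone (but-3-en-2-one) | C=CC(C)=O | starting material
3 | 2-methyl-2-(3-oxobutyl)cyclohexane-1,3-dione | CC(=O)CCC1(C)C(=O)CCCC1=O | intermediate (not isolated)
4 | (S)-Wieland–Miescher ketone, (8aS)-8a-methyl-3,4,8,8a-tetrahydronaphthalene-1,6(2H,7H)-dione | C[C@]12CCC(=O)C=C1CCCC2=O | intermediate
5 | (4aR)-4a-methyl-5-methylidene-4,4a,5,6,7,8-hexahydronaphthalen-2(3H)-one | C[C@]12CCC(=O)C=C1CCCC2=C | intermediate
6 | (4aS)-6-hydroxy-4a-methyl-5-methylidene-4,4a,5,6,7,8-hexahydronaphthalen-2(3H)-one (both C6 epimers) | C[C@]12CCC(=O)C=C1CCC(O)C2=C | intermediate (not isolated)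
7 | (4aS)-4a-methyl-5-methylidene-4,4a,7,8-tetrahydronaphthalene-2,6(3H,5H)-dione | C[C@]12CCC(=O)C=C1CCC(=O)C2=C | intermediate
8 | (4aR,5R)-4a,5-dimethyl-4,4a,7,8-tetrahydronaphthalene-2,6(3H,5H)-dione | C[C@]12CCC(=O)C=C1CCC(=O)[C@@H]2C | intermediate
9 | (4aR,5R,6S)-6-hydroxy-4a,5-dimethyl-4,4a,5,6,7,8-hexahydronaphthalen-2(3H)-one | C[C@]12CCC(=O)C=C1CC[C@H](O)[C@@H]2C | intermediate (not isolated)
10 | (1R,4aR,5R,6S,8aR)-1,8a-epoxy-6-hydroxy-4a,5-dimethyloctahydronaphthalen-2(1H)-one | C[C@]12CCC(=O)[C@@H]3O[C@]13CC[C@H](O)[C@@H]2C | intermediate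
11 | (1R,4aR,5R,6S,8aR)-3-acetyl-1,8a-epoxy-4a,5-dimethyl-2-oxodecahydronaphthalen-6-yl acetate (enolised; C3 of the naphthalene numbering not defined) | C[C@]12CC(C(C)=O)C(=O)[C@@H]3O[C@]13CC[C@H](OC(C)=O)[C@@H]2C | intermediate
12 | 3-(phenylselanyl) derivative of 11 | C[C@]12CC(C(C)=O)([Se]c4ccccc4)C(=O)[C@@H]3O[C@]13CC[C@H](OC(C)=O)[C@@H]2C | intermediate (not isolated)
13 | selenoxide of 12 | C[C@]12CC(C(C)=O)([Se](=O)c4ccccc4)C(=O)[C@@H]3O[C@]13CC[C@H](OC(C)=O)[C@@H]2C | intermediate (not isolated)
14 | (1R,4aR,5R,6S,8aR)-3-acetyl-1,8a-epoxy-4a,5-dimethyl-2-oxo-1,2,4a,5,6,7,8,8a-octahydronaphthalen-6-yl acetate | C[C@]12C=C(C(C)=O)C(=O)[C@@H]3O[C@]13CC[C@H](OC(C)=O)[C@@H]2C | intermediate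
15 | angelic acid, (2Z)-2-methylbut-2-enoic acid | C/C=C(/C)C(=O)O | starting material
16 | CNP0196241.1 (name as in step 8) | C/C=C(/C)C(=O)O[C@@H]1C(=O)C(C(C)=O)=C[C@]2(C)[C@@H](C)[C@@H](OC(C)=O)CC[C@]12O | target

**Totals**
Total steps: 8. Longest linear sequence: 8.

**Three steps most likely to fail**

Step 8 (the new C–O bond formation). The angelate may be too weak a nucleophile, or the product may dehydrate to the 9-acyloxy dienone. The fallback sets out from 14. Acid-catalysed hydrolysis (cat. HClO4, THF–H2O, 0 °C) should admit water at C9 for the same steric and electronic reasons. It gives the trans-diol (1S,4aR,5R,6S,8aR)-3-acetyl-1,8a-dihydroxy-4a,5-dimethyl-2-oxo-1,2,4a,5,6,7,8,8a-octahydronaphthalen-6-yl acetate F5. Separately, 15 is converted with 2,4,6-trichlorobenzoyl chloride and Et3N into angelic 2,4,6-trichlorobenzoic anhydride F6. Heating F5 with F6 in toluene at 80 °C without DMAP is the established isomerisation-free angeloylation. It esterifies only the secondary 9α-OH and returns to the route at 16.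

Step 5 (face selectivity of the epoxidation and the telescoped work-up). The α-epoxide may form in significant amount. For the fallback, the Selectride reaction is worked up without peroxide (triethanolamine) and 9 is isolated, so the fallback sets out from 9. Luche reduction (NaBH4, CeCl3·7H2O, MeOH, −78 °C) gives the pseudo-equatorial 8β-allylic alcohol (2S,4aR,5R,6S)-4a,5-dimethyl-2,3,4,4a,5,6,7,8-octahydronaphthalene-2,6-diol F1. Hydroxyl-directed epoxidation (VO(acac)2/t-BuOOH or m-CPBA) delivers oxygen syn to the 8β-OH. This gives (1S,2S,4aR,5R,6S,8aR)-1,8a-epoxy-4a,5-dimethyldecahydronaphthalene-2,6-diol F2. Sterically selective oxidation of the C8 carbinol (TEMPO, PhI(OAc)2, CH2Cl2) leaves the axial, 1,3-diaxially shielded 3β-OH alone and returns to the route at 10.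

Step 6 (double acetylation through an epoxy-ketone enolate). O-acetylation may be incomplete, the enolate may be O-acylated, or the enolate may decompose during the slow acyl transfer. The fallback sets out from 10. Ac2O, DMAP and pyridine give (1R,4aR,5R,6S,8aR)-1,8a-epoxy-4a,5-dimethyl-2-oxodecahydronaphthalen-6-yl acetate F3. LiHMDS (1.05 equiv, −78 °C) followed at once by acetaldehyde traps the enolate in a fast aldol addition. This gives the 3-(1-hydroxyethyl) ketone (new centres not defined) F4. Dess–Martin oxidation of F4 returns to the route at 11.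

**Further compounds**
F1 | step 5 | (2S,4aR,5R,6S)-4a,5-dimethyl-2,3,4,4a,5,6,7,8-octahydronaphthalene-2,6-diol | C[C@]12CC[C@H](O)C=C1CC[C@H](O)[C@@H]2C
F2 | step 5 | (1S,2S,4aR,5R,6S,8aR)-1,8a-epoxy-4a,5-dimethyldecahydronaphthalene-2,6-diol | C[C@]12CC[C@H](O)[C@@H]3O[C@]13CC[C@H](O)[C@@H]2C
F3 | step 6 | (1R,4aR,5R,6S,8aR)-1,8a-epoxy-4a,5-dimethyl-2-oxodecahydronaphthalen-6-yl acetate | C[C@]12CCC(=O)[C@@H]3O[C@]13CC[C@H](OC(C)=O)[C@@H]2C
F4 | step 6 | 3-(1-hydroxyethyl) derivative of F3 (new centres not defined) | C[C@]12CC(C(C)O)C(=O)[C@@H]3O[C@]13CC[C@H](OC(C)=O)[C@@H]2C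
F5 | step 8 | (1S,4aR,5R,6S,8aR)-3-acetyl-1,8a-dihydroxy-4a,5-dimethyl-2-oxo-1,2,4a,5,6,7,8,8a-octahydronaphthalen-6-yl acetate | O[C@@H]1C(=O)C(C(C)=O)=C[C@]2(C)[C@@H](C)[C@@H](OC(C)=O)CC[C@]12O
F6 | step 8 | angelic 2,4,6-trichlorobenzoic anhydride | C/C=C(/C)C(=O)OC(=O)c1c(Cl)cc(Cl)cc1Cl
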